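**Plan**

Retrosynthesis: the formyl group is cut back to the methyl of an isopropenyl group (allylic oxidation last); next the two ester C–O bonds and the side-chain carbinol C–H (acylations, ketone reduction); then the C2–C3 bond of the dihydrofuran ring; last the C–B and aryl O–vinyl bonds of the open precursor.
Enabling feature: in the furan ring, C3 (benzylic C–O) and C2 (bonded to ring O1 and to the 1,1-disubstituted alkene carbon) form a homoallylic alcohol unit O–C3–C2–C(=CH2). C2–C3 is therefore the bond that an O1-tethered (E)-γ-aryloxyallyl boronate makes when its O-bearing γ-carbon adds to the ortho formyl group; the exocyclic =CH2 is the former B–CH2.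
Forward: the benzene ring is bought; aryl vinyl ether by copper-catalysed O-vinylation; allyl boronate; oxidation and ring closure (the only ring made); C3 acylation; ketone reduction; side-chain acylation; allylic oxidation to the enal.
Stereochemistry: C3 from a chiral phosphoric acid; C2 from the E enol-ether geometry through the chair transition state (anti adduct = 2,3-trans), that geometry coming from syn-carboalumination; side-chain carbinol from asymmetric transfer hydrogenation; the 2-methylbutanoate centre is bought.

Key step: step 5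

Assumption: the (R)-phosphoric acid is taken to direct the tethered allylboronate to the Re face of the formyl group, as it does in intermolecular allylborations of aryl aldehydes; this is what fixes (3S).

Bpin = 4,4,5,5-tetramethyl-1,3,2-dioxaborolan-2-yl. (R)-TRIP = (R)-3,3'-bis(2,4,6-triisopropylphenyl)-1,1'-binaphthyl-2,2'-diyl hydrogen phosphate.

**Route**

Step 1
Reactants: 1 prop-2-yn-1-ol
Product: 3 (2E)-3-iodo-2-methylprop-2-en-1-ol, via alkenylalane 2 (not isolated)
Conditions: Me3Al (3 equiv), Cp2ZrCl2 (0.25 equiv), CH2Cl2, 0 °C to rt; then I2, THF, −30 to 0 °C; aq. K2CO3 work-up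
Reagents that add atoms: trimethylaluminium C[Al](C)C; iodine II
Why: Zirconium-catalysed syn-carboalumination of the terminal alkyne (Negishi carboalumination) puts methyl on the internal and aluminium on the terminal carbon, and iodinolysis of the C–Al bond with retention should give the E iodoalkene that later fixes the enol-ether geometry.

Step 2
Reactants: 3 (2E)-3-iodo-2-methylprop-2-en-1-ol; 4 1-[4-hydroxy-3-(hydroxymethyl)phenyl]ethan-1-one
Product: 5 1-[3-(hydroxymethyl)-4-{[(1E)-3-hydroxy-2-methylprop-1-en-1-yl]oxy}phenyl]ethan-1-one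
Conditions: CuI (copper monoiodide, 10 mol%), N,N-dimethylglycine hydrochloride (30 mol%), Cs2CO3 (2 equiv), 1,4-dioxane, 80 °C
Reagents that add atoms: none
Why: Ullmann-type copper-catalysed C–O coupling of a vinyl iodide with a phenoxide proceeds with retention of alkene geometry, and carbonate deprotonates only the phenol, so the E aryl vinyl ether (aryloxy cis to methyl, trans to CH2OH) should form in preference to ethers of the primary alcohols.

Step 3
Reactants: 5 1-[3-(hydroxymethyl)-4-{[(1E)-3-hydroxy-2-methylprop-1-en-1-yl]oxy}phenyl]ethan-1-one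
Product: 6 (2E)-3-[4-acetyl-2-(acetoxymethyl)phenoxy]-2-methylprop-2-en-1-yl acetate
Conditions: Ac2O, pyridine, DMAP (cat.), CH2Cl2, 0 °C
Reagents that add atoms: acetic anhydride CC(=O)OC(C)=O
Why: Acetylation of both primary alcohols provides in one operation the allylic leaving group for the borylation and a mask that keeps the benzylic oxygen from attacking the π-allyl intermediate of the next step.

Step 4
Reactants: 6 (2E)-3-[4-acetyl-2-(acetoxymethyl)phenoxy]-2-methylprop-2-en-1-yl acetate
Product: 8 1-[3-(hydroxymethyl)-4-{[(1E)-2-methyl-3-(Bpin)prop-1-en-1-yl]oxy}phenyl]ethan-1-one, via benzylic acetate 7 (not isolated)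
Conditions: B2pin2 (1.1 equiv), Pd2(dba)3 (2.5 mol%), DMSO, 50 °C; then K2CO3, MeOH, 0 °C
Reagents that add atoms: bis(pinacolato)diboron CC1(C)OB(OC1(C)C)B1OC(C)(C)C(C)(C)O1
Why: Zerovalent palladium ionises only the allylic acetate (Miyaura-type borylation of allyl acetates); the aryloxy group should stay syn in the π-allyl complex, and boron is delivered to the unsubstituted CH2 terminus to give the E allylboronate, after which carbonate-catalysed methanolysis frees the benzylic alcohol.

Step 5
Reactants: 8 1-[3-(hydroxymethyl)-4-{[(1E)-2-methyl-3-(Bpin)prop-1-en-1-yl]oxy}phenyl]ethan-1-one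
Product: 11 1-[(2R,3S)-3-hydroxy-2-(prop-1-en-2-yl)-2,3-dihydro-1-benzofuran-5-yl]ethan-1-one, via aldehyde 9 (not isolated), via pinacol borate 10 (not isolated)
Conditions: Dess–Martin periodinane, NaHCO3, CH2Cl2, −15 °C; cold filtration into toluene at −78 °C; (R)-TRIP (10 mol%), 4 Å molecular sieves, −60 °C; aq. NaHCO3 work-up
Reagents that add atoms: none
Why: Proposed new method: buffered Dess–Martin oxidation gives aldehyde 9, whose pinacol allylboronate adds through its oxygen-bearing γ-carbon to the formyl carbon in a six-membered chair transition state (B–O=C···Cγ=Cβ–Cα) that the chiral phosphoric acid accelerates and biases by hydrogen bonding to a boronate oxygen and the formyl C–H; the closest known reaction types are the chiral-phosphoric-acid-catalysed allyl- and crotylboration of aryl aldehydes (intermolecular) and the uncatalysed, stereospecific intramolecular allylboration of (E)-γ-(formylalkoxy)allylboronates to trans-2-alkenyl-3-hydroxy cyclic ethers, which have not been combined. The dihydrofuran ring closes 5-exo-trig at the carbonyl carbon with the reacting Cβ=Cγ bond exocyclic to the new ring, and the B–CH2 carbon becomes the exocyclic methylene of the isopropenyl group. C3 is set by the catalyst, the (R)-acid being expected to direct attack to the Re face of the formyl group (3S); C2 is set by the E geometry, because the aryloxy group and the aryl group both sit equatorial in the chair, which gives the anti adduct, that is the 2,3-trans ring (2R). The step needs catalyst control over the uncatalysed closure and chemoselectivity for the aldehyde over the aryl ketone: the former should be secured by generating 9 cold and keeping it at −60 °C, where only the acid-bound pathway is fast, the latter by the inertness of pinacol allylboronates toward ketones.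

Step 6
Reactants: 11 1-[(2R,3S)-3-hydroxy-2-(prop-1-en-2-yl)-2,3-dihydro-1-benzofuran-5-yl]ethan-1-one; 12 3-methylbutanoic anhydride
Product: 13 (2R,3S)-5-acetyl-2-(prop-1-en-2-yl)-2,3-dihydro-1-benzofuran-3-yl 3-methylbutanoate
Conditions: DMAP (cat.), Et3N, CH2Cl2, 0 °C
Reagents that add atoms: none
Why: DMAP-catalysed acylation of the secondary benzylic alcohol under basic conditions avoids ionisation at C3 (which would lead to the benzofuran) and leaves both ring stereocentres untouched.

Step 7
Reactants: 13 (2R,3S)-5-acetyl-2-(prop-1-en-2-yl)-2,3-dihydro-1-benzofuran-3-yl 3-methylbutanoate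
Product: 14 (2R,3S)-5-[(1R)-1-hydroxyethyl]-2-(prop-1-en-2-yl)-2,3-dihydro-1-benzofuran-3-yl 3-methylbutanoate
Conditions: RuCl[(R,R)-TsDPEN](p-cymene) (1 mol%), HCO2H/Et3N (5:2), CH2Cl2, rt
Reagents that add atoms: none
Why: Noyori asymmetric transfer hydrogenation of the aryl methyl ketone with the (R,R)-catalyst should give the (R)-1-arylethanol under catalyst control, and it spares the isopropenyl group that a borane reduction would endanger.

Step 8
Reactants: 14 (2R,3S)-5-[(1R)-1-hydroxyethyl]-2-(prop-1-en-2-yl)-2,3-dihydro-1-benzofuran-3-yl 3-methylbutanoate; 15 (2R)-2-methylbutanoic acid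
Product: 16 (1R)-1-[(2R,3S)-3-[(3-methylbutanoyl)oxy]-2-(prop-1-en-2-yl)-2,3-dihydro-1-benzofuran-5-yl]ethyl (2R)-2-methylbutanoate
Conditions: DCC, DMAP (0.1 equiv), CH2Cl2, 0 °C to rt
Reagents that add atoms: none
Why: Steglich esterification acylates the only free hydroxyl with retention at the carbinol carbon, and with DMAP kept catalytic at low temperature the α-stereocentre of the acid should not epimerise.

Step 9
Reactants: 16 (1R)-1-[(2R,3S)-3-[(3-methylbutanoyl)oxy]-2-(prop-1-en-2-yl)-2,3-dihydro-1-benzofuran-5-yl]ethyl (2R)-2-methylbutanoate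
Product: 17 (1R)-1-[(2R,3S)-2-(3-hydroxyprop-1-en-2-yl)-3-[(3-methylbutanoyl)oxy]-2,3-dihydro-1-benzofuran-5-yl]ethyl (2R)-2-methylbutanoate
Conditions: SeO2 (0.5 equiv), t-BuOOH (3 equiv), CH2Cl2, rt
Reagents that add atoms: tert-butyl hydroperoxide CC(C)(C)OO
Why: Riley allylic oxidation (ene reaction, then [2,3]-sigmatropic shift) of a 1,1-disubstituted alkene should oxidise the methyl group in preference to the tertiary C2–H and return the double bond to the exocyclic position; the catalytic room-temperature variant stops mainly at the allylic alcohol, and any enal already formed is carried through step 10.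

Step 10
Reactants: 17 (1R)-1-[(2R,3S)-2-(3-hydroxyprop-1-en-2-yl)-3-[(3-methylbutanoyl)oxy]-2,3-dihydro-1-benzofuran-5-yl]ethyl (2R)-2-methylbutanoate
Product: 18 (1R)-1-[(2R,3S)-3-[(3-methylbutanoyl)oxy]-2-(3-oxoprop-1-en-2-yl)-2,3-dihydro-1-benzofuran-5-yl]ethyl (2R)-2-methylbutanoate
Conditions: MnO2 (activated, excess), CH2Cl2, rt
Reagents that add atoms: none
Why: MnO2 oxidises allylic alcohols selectively to enals under neutral conditions, so the acid-labile benzylic esters and all four stereocentres should survive.

**Compound list**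

1 | prop-2-yn-1-ol | C#CCO | starting material
2 | [(1E)-3-[(dimethylalumanyl)oxy]-2-methylprop-1-en-1-yl]dimethylalumane | C[Al](C)OC/C(C)=C/[Al](C)C | intermediate
3 | (2E)-3-iodo-2-methylprop-2-en-1-ol | OC/C(C)=C/I | intermediate
4 | 1-[4-hydroxy-3-(hydroxymethyl)phenyl]ethan-1-one | CC(=O)c1ccc(O)c(CO)c1 | starting material
5 | 1-[3-(hydroxymethyl)-4-{[(1E)-3-hydroxy-2-methylprop-1-en-1-yl]oxy}phenyl]ethan-1-one | CC(=O)c1ccc(O/C=C(\C)CO)c(CO)c1 | intermediate
6 | (2E)-3-[4-acetyl-2-(acetoxymethyl)phenoxy]-2-methylprop-2-en-1-yl acetate | CC(=O)c1ccc(O/C=C(\C)COC(C)=O)c(COC(C)=O)c1 | intermediate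
7 | [5-acetyl-2-{[(1E)-2-methyl-3-(4,4,5,5-tetramethyl-1,3,2-dioxaborolan-2-yl)prop-1-en-1-yl]oxy}phenyl]methyl acetate | CC(=O)c1ccc(O/C=C(\C)CB2OC(C)(C)C(C)(C)O2)c(COC(C)=O)c1 | intermediate
8 | 1-[3-(hydroxymethyl)-4-{[(1E)-2-methyl-3-(4,4,5,5-tetramethyl-1,3,2-dioxaborolan-2-yl)prop-1-en-1-yl]oxy}phenyl]ethan-1-one | CC(=O)c1ccc(O/C=C(\C)CB2OC(C)(C)C(C)(C)O2)c(CO)c1 | intermediate
9 | 5-acetyl-2-{[(1E)-2-methyl-3-(4,4,5,5-tetramethyl-1,3,2-dioxaborolan-2-yl)prop-1-en-1-yl]oxy}benzaldehyde | CC(=O)c1ccc(O/C=C(\C)CB2OC(C)(C)C(C)(C)O2)c(C=O)c1 | intermediate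
10 | 1-[(2R,3S)-2-(prop-1-en-2-yl)-3-[(4,4,5,5-tetramethyl-1,3,2-dioxaborolan-2-yl)oxy]-2,3-dihydro-1-benzofuran-5-yl]ethan-1-one | C=C(C)[C@H]1Oc2ccc(C(C)=O)cc2[C@@H]1OB3OC(C)(C)C(C)(C)O3 | intermediate
11 | 1-[(2R,3S)-3-hydroxy-2-(prop-1-en-2-yl)-2,3-dihydro-1-benzofuran-5-yl]ethan-1-one | C=C(C)[C@H]1Oc2ccc(C(C)=O)cc2[C@@H]1O | intermediate
12 | 3-methylbutanoic anhydride | CC(C)CC(=O)OC(=O)CC(C)C | starting material
13 | (2R,3S)-5-acetyl-2-(prop-1-en-2-yl)-2,3-dihydro-1-benzofuran-3-yl 3-methylbutanoate | C=C(C)[C@H]1Oc2ccc(C(C)=O)cc2[C@@H]1OC(=O)CC(C)C | intermediate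
14 | (2R,3S)-5-[(1R)-1-hydroxyethyl]-2-(prop-1-en-2-yl)-2,3-dihydro-1-benzofuran-3-yl 3-methylbutanoate | C=C(C)[C@H]1Oc2ccc([C@@H](C)O)cc2[C@@H]1OC(=O)CC(C)C | intermediate
15 | (2R)-2-methylbutanoic acid | CC[C@@H](C)C(=O)O | starting material
16 | (1R)-1-[(2R,3S)-3-[(3-methylbutanoyl)oxy]-2-(prop-1-en-2-yl)-2,3-dihydro-1-benzofuran-5-yl]ethyl (2R)-2-methylbutanoate | C=C(C)[C@H]1Oc2ccc([C@@H](C)OC(=O)[C@H](C)CC)cc2[C@@H]1OC(=O)CC(C)C | intermediate
17 | (1R)-1-[(2R,3S)-2-(3-hydroxyprop-1-en-2-yl)-3-[(3-methylbutanoyl)oxy]-2,3-dihydro-1-benzofuran-5-yl]ethyl (2R)-2-methylbutanoate | C=C(CO)[C@H]1Oc2ccc([C@@H](C)OC(=O)[C@H](C)CC)cc2[C@@H]1OC(=O)CC(C)C | intermediate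
18 | (1R)-1-[(2R,3S)-3-[(3-methylbutanoyl)oxy]-2-(3-oxoprop-1-en-2-yl)-2,3-dihydro-1-benzofuran-5-yl]ethyl (2R)-2-methylbutanoate (CNP0154159.1) | C=C(C=O)[C@H]1Oc2ccc([C@@H](C)OC(=O)[C@H](C)CC)cc2[C@@H]1OC(=O)CC(C)C | target

**Count**

Total step count: 10. Longest linear sequence: 10 (steps 1 to 10; compounds 4, 12 and 15 enter along the way).

**Steps most likely to fail**

Step 5 (proposed new method). The uncatalysed closure may set in during or after the oxidation, or the tethered chair may fit poorly in the catalyst pocket; either would erode facial selectivity at the formyl group. Fallback with known chemistry, setting out from 8: oxidation with MnO2 in CH2Cl2 at room temperature and gentle warming would let aldehyde 9 close without catalyst. This is the known stereospecific intramolecular allylboration of an (E)-γ-oxyallylboronate and should give the trans ring in both mirror-image forms: 10 together with (2S,3R)-pinacol borate F1, hydrolysed on work-up to 11 together with (2S,3R)-alcohol F2. Acylative kinetic resolution of this pair with anhydride 12 and the chiral isothiourea benzotetramisole would follow, using the enantiomer that acylates (R)-1-arylalkanols faster, since the (3S) carbinol has the same spatial arrangement of OH, aryl and alkyl. It should convert 11 into 13 and leave F2 to be removed by chromatography. The route is rejoined at 13.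

Step 9. Oxidation may occur at the tertiary allylic C2–H instead of the methyl group, or selenous acid may over-oxidise the product or solvolyse the benzylic esters. Fallback setting out from 16: selenium-catalysed ene-type allylic chlorination (N-chlorosuccinimide, PhSeCl cat., CH2Cl2, rt) should give the transposed allylic chloride, which for an isopropenyl group is the 2-(3-chloroprop-1-en-2-yl) compound F3. Kornblum-type oxidation with N-methylmorpholine N-oxide (NaI cat., MeCN, rt) would then convert CH2Cl directly into the formyl group. The route is rejoined at 18, without passing through 17.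

Step 2. The C–O coupling of the electron-poor phenoxide may be sluggish, a primary alcohol may be vinylated in competition, or the alkene geometry may erode under the copper and base conditions. Fallback setting out from 3: palladium-catalysed Miyaura borylation of the vinyl iodide (PdCl2(dppf), B2pin2, KOPh, toluene, 50 °C) would give the (E)-alkenylboronate F4. Oxidative Chan–Lam coupling of F4 with phenol 4 (Cu(OAc)2, pyridine, 4 Å molecular sieves, air, CH2Cl2, rt) proceeds by a different mechanism, at room temperature and without carbonate base, with retention of geometry. The route is rejoined at 5.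

**Further compounds**

F1 | step 5 | 1-[(2S,3R)-2-(prop-1-en-2-yl)-3-[(4,4,5,5-tetramethyl-1,3,2-dioxaborolan-2-yl)oxy]-2,3-dihydro-1-benzofuran-5-yl]ethan-1-one | C=C(C)[C@@H]1Oc2ccc(C(C)=O)cc2[C@H]1OB3OC(C)(C)C(C)(C)O3
F2 | step 5 | 1-[(2S,3R)-3-hydroxy-2-(prop-1-en-2-yl)-2,3-dihydro-1-benzofuran-5-yl]ethan-1-one | C=C(C)[C@@H]1Oc2ccc(C(C)=O)cc2[C@H]1O
F3 | step 9 | (1R)-1-[(2R,3S)-2-(3-chloroprop-1-en-2-yl)-3-[(3-methylbutanoyl)oxy]-2,3-dihydro-1-benzofuran-5-yl]ethyl (2R)-2-methylbutanoate | C=C(CCl)[C@H]1Oc2ccc([C@@H](C)OC(=O)[C@H](C)CC)cc2[C@@H]1OC(=O)CC(C)C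
F4 | step 2 | (2E)-2-methyl-3-(4,4,5,5-tetramethyl-1,3,2-dioxaborolan-2-yl)prop-2-en-1-ol | OC/C(C)=C/B1OC(C)(C)C(C)(C)O1
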